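The data come from a simulation for an exercise, and the scatter is random.

In a one-step world Xa and Xb turn into Xp until the limiting reagent is gone, and in the epsilon flask that is Xa, charged at 80.0 mM against 160 mM of Xb. The flasks, the readings and the questions are these.

| flask | Xa | Xb | Xc | Xp | time |
|---|---|---|---|---|---|
| epsilon | 80.0 mM | 160 mM | 0.160 mM |  |  |
| alpha | 40.0 mM | 120 mM | 0.160 mM |  |  |
| gamma | 80.0 mM | 160 mM | 0.160 mM | 24.0 mM |  |
| delta | 80.0 mM | 160 mM | 0.320 mM |  |  |
| beta | 20.0 mM | 160 mM | 0.160 mM |  | 68 h |

- epsilon run (time / h: [Xp] / mM): 3.9: 7.56; 12: 13.21; 22: 15.75; 36: 17.96; 51: 18.64; 68: 19.41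
- alpha run (time / h: [Xp] / mM): 3.9: 5.82; 12: 11.20; 22: 13.89; 36: 15.58; 51: 17.11; 68: 17.52
- gamma run (time / h: [Xp] / mM): 3.9: 31.48; 12: 37.31; 22: 39.96; 36: 41.81; 51: 43.31; 68: 43.60
- delta run (time / h: [Xp] / mM): 3.9: 17.73; 12: 29.10; 22: 33.74; 36: 35.06; 51: 35.75; 68: 35.76

(readings scatter by 0.2 mM)

* order of the initial rate in [Xc], near the charge of the epsilon run, the rate being that where two percent of its Xa are Xp
* Xp in the beta run at 68 h, as a share of the Xa charged

- Overall: Xa + Xb -> Xp, with Xc as catalyst.
- Constant volume, constant temperature.
- The analysis sees a species whether free or bound.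
- An order is taken over about fifteen percent of the charge, up and down.

The epsilon curve leaves that picture early. Its mean slope over the first 3.9 h is 1.94 mM/h, its knee lies near 12 h, and at 68 h it reads 19.41 mM, with 60.6 mM of the Xa charged not turned to Xp. From the knee on, Xp gains on average 3.57 mM for each factor e in time, so the readings show a creep and no flat level. Gamma, given 24.0 mM of Xp, makes 19.6 mM by 68 h, close to epsilon's total.

Call the reach of a flask its Xp at 68 h with the slowing from thinning Xa added back. Suppose the rate follows Xa/(Xa + K), where K, the saturation constant, is the Xa at which thinning halves the rate. Each mM of Xp then costs one plus K over the Xa left, and summed over the run, Xp + K ln(charge/left) = reach.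

Alpha has 120 mM of Xb. Taking its lower charge as a proportionally shorter clock puts its reach 1.03 mM below epsilon's. The rest of the gap between their readings at 68 h gives a reading of K = 2.89 mM, and on that reading epsilon's reach is 20.2 mM.

Beta shares epsilon's Xb and Xc, so this reckoning gives it the same reach. A trial of 15.0 mM costs 19.0 mM of reach, and each further mM costs 1.58, so beta should hold 15.8 mM, which is 78.8 % of its charge.

For the order, delta holds 2.35 times epsilon's Xp at 3.9 h and 2.20 times at 12 h. The ratio is lower at the later reading, so this reckoning puts the mean order over that doubling of Xc above 1.23, and takes the order asked to lie there too.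

The forecast, holding that “The total is limited by catalyst life”, gives 1.4 for the order and 70 % for beta, lower than the share reckoned here.

The simulation gives 81.1 % for beta, which is 16.2 mM of Xp, and 1.9 for the order.

    Xc + Xa → Xc.Xa (2027 /M/h)
    Xc.Xa + Xb → Z (374.4 /M/h)
    Z → Xp + Xc (108.7 /h)
    Xc + J → L
    2 Xb → Q (2.534 /M/h)

By the step in which two Xb give Q alone, the first half-life of Xb at beta's charge is 1.23 h. Carried to delta, K adds 1.71 mM to its 35.76 mM at 68 h, for a reach of 37.5 mM, which is 1.86 times epsilon's.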